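## The problem

2,3,4,7-Tetrabromoindole 7 is a flat bicycle, a pyrrole ring fused to a benzene ring, with no stereocenter, so the whole difficulty is positional. Four ring carbons carry bromine: C2 and C3 on the pyrrole ring and C4 and C7 on the benzene ring, the last two para to each other and each next to a ring-fusion carbon. C3 and, after it, C2 are where an indole meets electrophiles unaided, whereas electrophilic bromination of the benzene ring goes to C5 and C6 and reaches neither C4 nor C7. The C4 bromine can be bought with the starting material, which leaves C7 as the one carbon that needs a directing element. The fragile part is the N–H 2,3-dibromopyrrole half, which is open to protonation at C3, to attack of water at C2 on the way into the oxindole series, to further oxidation and to photolytic loss of bromine, so it should be made last and kept from acid, light and prolonged heating. What allows a short synthesis is that C7–H lies directly beside N1–H. In iridium-catalysed C–H borylation the N–H group sends boron first to C2 and then, once C2 is occupied, to C7, so boron can mark exactly the two carbons that must become C–Br while C3–H remains the innately nucleophilic site.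

## Retrosynthesis

**Target 7 back to diboronate 4.** Three C–Br bonds are cut at once: C2–Br and C7–Br go back to C–B bonds and C3–Br goes back to C–H. Cutting C7–Br back to C–H instead would be pointless, since no electrophile re-enters at C7. Cutting only the two pyrrole bromines would leave a benzene-ring dibromide that has to be made by building a ring. The precursor 4 carries only the robust C4 bromine and two pinacolboronates, so all the labile C–Br bonds appear in the last operation. The forward reaction asks copper dibromide for two ipso-substitutions of boron and one aromatic substitution at C3 in a single flask, through the intermediates 5 and 6, which are not isolated. It also asks that 7 survive until it is taken out of the medium.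

**Diboronate 4 back to 4-bromoindole 1 and bis(pinacolato)diboron 2.** The C2–B and C7–B bonds are cut and both are made by C–H borylation, through the 2-monoboronate 3. C2 is the innate first site of an N–H indole; C7 is reached because the N–H group directs the second borylation to its neighbour. The C4 bromine helps rather than hinders: it blocks C4, shields C5, and with the new boron at C7 leaves no unhindered C–H for a third borylation. The forward reaction must prefer C7 over the sterically open C6 in 3 and must leave the aryl bromide alone.

**Starting materials.** 1 and 2 are catalogue compounds. The skeleton and the C4 bromine are bought, so no ring is closed and no C–C bond is formed anywhere in the route.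

## Roads not taken

Alternative 1: benzene ring by Diels–Alder reaction of a dibromothiophene dioxide.
- Cut: C3a–C4 and C7–C7a, so that the carbocycle is assembled with both of its bromines in place.
- Forward key step: 2,5-dibromothiophene 1,1-dioxide A1 reacts as an electron-poor diene with the enecarbamate tert-butyl 2,3-dihydropyrrole-1-carboxylate A2. Loss of sulfur dioxide from the cycloadduct gives the cis-fused dibromotetrahydroindole A3.
- Merits: the symmetric diene leaves no regiochemical question, and the C4 and C7 bromines are placed without any directing effect. In certainty of bromine position on the benzene ring this road is at least as good as the chosen one.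
- Weak points: A1 must first be made by oxidising an electron-poor thiophene with a strong oxygen-transfer reagent. The two stereocenters of A3 are made only to be destroyed. The cyclohexadiene must be aromatised by loss of hydrogen, while the easier path after double-bond migration is loss of HBr, which would delete one of the bromines. After aromatisation to the N-Boc indoline A4, Boc removal, dehydrogenation to the indole and bromination at C2 and C3 are still needed.
- Comparison: about six operations against two, and the fragile dibromopyrrole must still be made at the end. The chosen plan sets its N–H-directed C7 borylation against the certainty of this cycloaddition.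

Alternative 2: pyrrole ring closure of a dibromoalkene that delivers C2 with its bromine.
- Cut: N1–C2.
- Forward key step: the sulfonamide N-[3,6-dibromo-2-(2,2-dibromoethenyl)phenyl]methanesulfonamide A5 is treated with a fluoride source or a carbonate base. Loss of HBr and attack of nitrogen on the bromoalkyne or bromoalkene carbon give the N-mesyl 2,4,7-tribromoindole A6.
- Merits: three of the four bromines are in place after the closure. The C2 bromine arrives with the ring and does not depend on a boronate prone to protodeboronation. The electron-poor N-sulfonyl indole is far more robust than an N–H bromoindole, and in this handling of the labile half the road is better than the chosen plan.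
- Weak points: A5 requires a 1,2,3,4-tetrasubstituted benzene whose aldehyde sits between a bromine and the nitrogen. The obvious precursor, 3,6-dibromo-2-nitrobenzaldehyde A7, is not a common catalogue compound and needs a regioselective synthesis of its own. The dibromo-olefination then takes place at a doubly flanked aldehyde. After the key step, C3 bromination of a deactivated indole and removal of the mesyl group remain.
- Comparison: seven or more steps against two. The chosen plan accepts a free N–H throughout in exchange for that brevity and limits the exposure of the sensitive product to a single step.

Alternative 3: Hemetsberger nitrene closure.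
- Cut: N1–C7a.
- Forward key step: ethyl (Z)-2-azido-3-(2,5-dibromophenyl)acrylate A8, made by condensing 2,5-dibromobenzaldehyde A9 with ethyl azidoacetate A10, is heated in xylene. Loss of dinitrogen and insertion into the only free ortho C–H give ethyl 4,7-dibromoindole-2-carboxylate A11.
- Merits: cheap starting materials, no precious metal, unambiguous regiochemistry because the other ortho carbon carries bromine, and classical chemistry in every step. In reliability per step this road is better than the chosen plan. Its final dibromination of 4,7-dibromoindole A12 with an electrophilic bromine source in an anhydrous, acid-free medium would also be gentler on the product than hot aqueous copper dibromide.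
- Weak points: the C2 ester carbon is introduced only to be excised, so hydrolysis of A11 and a hot copper-mediated decarboxylation in the presence of two aryl bromides must precede the dibromination of A12. The condensation of ortho-substituted benzaldehydes such as A9 with A10 is often inefficient, and an organic azide is heated.
- Comparison: five steps against two. The chosen plan offers direct replacement of boron by bromine and no placeholder carbon, and it carries a real risk in its last step, for which a stepwise fallback is given below.

Key step: step 2

Assumption: the three brominations of the key step are expected in the order C3, C2, C7; the route does not depend on that order, because every path ends at 7.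

## Steps

Step 1
Reactants: 1 4-bromo-1H-indole; 2 bis(pinacolato)diboron
Product: 4 4-bromo-2,7-bis(4,4,5,5-tetramethyl-1,3,2-dioxaborolan-2-yl)-1H-indole, via 4-bromo-2-(pinacolboryl)-1H-indole 3 (not isolated)
Conditions: B2pin2 (2.2 equiv), [Ir(OMe)(cod)]2 (2.5 mol %), 4,4'-di-tert-butyl-2,2'-bipyridine (5 mol %), THF, 65 °C, N2
Reagents that add atoms: bis(pinacolato)diboron (compound 2), CC1(C)OB(OC1(C)C)B1OC(C)(C)C(C)(C)O1
Why: Iridium-catalysed C–H borylation through a tris(boryl) complex of trivalent iridium; an N–H indole is borylated first at C2 and then at C7, the position beside the directing N–H group. The C4 bromine is inert to the catalyst, blocks C4 and shields C5, and C6 is neither directed nor activated, so the 2,7-diboronate should be the main product.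

Step 2
Reactants: 4 4-bromo-2,7-bis(4,4,5,5-tetramethyl-1,3,2-dioxaborolan-2-yl)-1H-indole
Product: 7 2,3,4,7-tetrabromo-1H-indole, via 3,4-dibromo-2,7-bis(pinacolboryl)-1H-indole 5 (not isolated), via 2,3,4-tribromo-7-(pinacolboryl)-1H-indole 6 (not isolated)
Conditions: CuBr2 (7.5 equiv), MeOH/H2O (1:1), N2, dark, 23 °C then 80 °C; aq NH3/NH4Cl wash
Reagents that add atoms: copper dibromide, Br[Cu]Br
Why: C3, the innately nucleophilic carbon, should be brominated first by electrophilic aromatic substitution, two CuBr2 delivering one bromine and leaving two CuBr and HBr, to give 5. Each boronate then transmetalates to divalent copper, a second CuBr2 oxidises the aryl copper bromide to trivalent copper, and C–Br reductive elimination puts bromine exactly where boron stood, the heteroaryl C2 boronate reacting first to give 6 and the aryl C7 boronate then giving 7. The closest known reaction types are the bromodeboronation of aryl pinacolboronates with CuBr2 in aqueous methanol, usually run directly after an iridium borylation, and the C3 bromination of indoles with CuBr2. No ring is closed and no stereocenter is formed. The selectivity needed is positional only, bromine at C2, C3 and C7 and none at C5 or C6; it is secured by the two boron markers, by the nucleophilicity of C3, and by the deactivation of C5 and C6 through their neighbouring bromines. Should the C2 boronate be lost by protodeboronation, the C2–H of the 3-bromoindole is the next most nucleophilic carbon and the excess CuBr2 should brominate it, so both paths converge on 7. The C4 bromine is a spectator, since neither monovalent nor divalent copper inserts into an aryl bromide under these conditions. The reaction is stopped as soon as 6 is consumed, and 7 is taken out of the acidic medium by a basic wash and chromatographed on base-washed silica in the dark.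

## Compound list

1 | 4-bromo-1H-indole | Brc1cccc2[nH]ccc12 | starting material
2 | bis(pinacolato)diboron | CC1(C)OB(OC1(C)C)B1OC(C)(C)C(C)(C)O1 | starting material
3 | 4-bromo-2-(4,4,5,5-tetramethyl-1,3,2-dioxaborolan-2-yl)-1H-indole | CC1(C)OB(OC1(C)C)c1cc2c(Br)cccc2[nH]1 | intermediate
4 | 4-bromo-2,7-bis(4,4,5,5-tetramethyl-1,3,2-dioxaborolan-2-yl)-1H-indole | CC1(C)OB(OC1(C)C)c1cc2c(Br)ccc(B3OC(C)(C)C(C)(C)O3)c2[nH]1 | intermediate
5 | 3,4-dibromo-2,7-bis(4,4,5,5-tetramethyl-1,3,2-dioxaborolan-2-yl)-1H-indole | CC1(C)OB(OC1(C)C)c1[nH]c2c(B3OC(C)(C)C(C)(C)O3)ccc(Br)c2c1Br | intermediate
6 | 2,3,4-tribromo-7-(4,4,5,5-tetramethyl-1,3,2-dioxaborolan-2-yl)-1H-indole | CC1(C)OB(OC1(C)C)c1ccc(Br)c2c(Br)c(Br)[nH]c12 | intermediate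
7 | 2,3,4,7-tetrabromo-1H-indole | Brc1[nH]c2c(Br)ccc(Br)c2c1Br | target

## Step count and risks

Total steps: 2. Longest linear sequence: 2 steps (1 to 4 to 7). Because the route has only two steps, both are assessed below, and step 1 is the only step that can stand beside the key step.

**Step 2 (key step).** The most likely failure is degradation of the pyrrole half once it carries bromine at C2 and C3. The C7 exchange is the slowest of the three events and needs heating in an aqueous medium that becomes acidic. During that time, protonation at C3 followed by attack of water at C2, or a second bromination at C3, can lead into the oxindole and isatin series. Alongside this, protodeboronation at C7, an ortho-substituted aryl boronate, may outrun transmetalation to copper and leave C7–H.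

The fallback separates the events and forms the most sensitive bond last; it sets out from 4 and comes back to the route at 7. The C2 boronate, the more labile of the two, is removed selectively by protodeboronation with catalytic Bi(OAc)3 in MeOH/THF to give 4-bromo-7-(pinacolboryl)-1H-indole F1. CuBr2 (about 4.5 equiv) in aqueous methanol then exchanges the C7 boron for bromine and brominates C3, giving 3,4,7-tribromo-1H-indole F2. The C2 bromine is finally introduced by electrophilic substitution with N-bromosuccinimide (1 equiv) in THF at 0 °C in the dark, which gives 7 in an anhydrous medium free of acid. In this sequence the copper step no longer has to compete with loss of boron at C2, and the 2-bromoindole never meets hot aqueous acid.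

**Step 1.** The most likely failure is incomplete site control in the second borylation, with the sterically open C6–H (meta to bromine) competing with the N–H-directed C7–H. Partial loss of the C2 boronate by protodeboronation during chromatography is also possible.

The fallback fixes C7 through a covalent tether; it sets out from 1 and comes back to the route at 4. Dehydrogenative N-silylation of 1 with Et2SiH2 and catalytic [RuCl2(p-cymene)]2 gives 4-bromo-1-(diethylsilyl)-1H-indole F3. Its Si–H bond binds the iridium catalyst ([IrCl(cod)]2, 4,4'-di-tert-butyl-2,2'-bipyridine, B2pin2, catalytic HBpin, THF, 80 °C) and delivers boron to C7 through a five-membered metallacycle, giving 4-bromo-1-(diethylsilyl)-7-(pinacolboryl)-1H-indole F4. Aqueous NaOAc cleaves the N–Si bond to 4-bromo-7-(pinacolboryl)-1H-indole F5 (the same substance as F1). An undirected borylation of this 7-boronate with B2pin2 and the catalyst of step 1, which takes the innate C2 position of an N–H indole, returns to 4.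

## Further compounds

F1 | step 2 | 4-bromo-7-(4,4,5,5-tetramethyl-1,3,2-dioxaborolan-2-yl)-1H-indole | CC1(C)OB(OC1(C)C)c1ccc(Br)c2cc[nH]c12
F2 | step 2 | 3,4,7-tribromo-1H-indole | Brc1c[nH]c2c(Br)ccc(Br)c12
F3 | step 1 | 4-bromo-1-(diethylsilyl)-1H-indole | CC[SiH](CC)n1ccc2c(Br)cccc21
F4 | step 1 | 4-bromo-1-(diethylsilyl)-7-(4,4,5,5-tetramethyl-1,3,2-dioxaborolan-2-yl)-1H-indole | CC[SiH](CC)n1ccc2c(Br)ccc(B3OC(C)(C)C(C)(C)O3)c21
F5 | step 1 | 4-bromo-7-(4,4,5,5-tetramethyl-1,3,2-dioxaborolan-2-yl)-1H-indole | CC1(C)OB(OC1(C)C)c1ccc(Br)c2cc[nH]c12
A1 | alternative 1 | 2,5-dibromothiophene 1,1-dioxide | O=S1(=O)C(Br)=CC=C1Br
A2 | alternative 1 | tert-butyl 2,3-dihydro-1H-pyrrole-1-carboxylate | CC(C)(C)OC(=O)N1CCC=C1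
A3 | alternative 1 | tert-butyl cis-4,7-dibromo-2,3,3a,7a-tetrahydroindole-1-carboxylate (racemic, relative configuration shown) | CC(C)(C)OC(=O)N1CC[C@@H]2C(Br)=CC=C(Br)[C@H]12
A4 | alternative 1 | tert-butyl 4,7-dibromoindoline-1-carboxylate | CC(C)(C)OC(=O)N1CCc2c(Br)ccc(Br)c21
A5 | alternative 2 | N-[3,6-dibromo-2-(2,2-dibromoethenyl)phenyl]methanesulfonamide | CS(=O)(=O)Nc1c(Br)ccc(Br)c1C=C(Br)Br
A6 | alternative 2 | 2,4,7-tribromo-1-(methylsulfonyl)-1H-indole | CS(=O)(=O)n1c(Br)cc2c(Br)ccc(Br)c21
A7 | alternative 2 | 3,6-dibromo-2-nitrobenzaldehyde | O=Cc1c(Br)ccc(Br)c1[N+](=O)[O-]
A8 | alternative 3 | ethyl (Z)-2-azido-3-(2,5-dibromophenyl)acrylate | CCOC(=O)/C(N=[N+]=[N-])=C/c1cc(Br)ccc1Br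
A9 | alternative 3 | 2,5-dibromobenzaldehyde | O=Cc1cc(Br)ccc1Br
A10 | alternative 3 | ethyl azidoacetate | CCOC(=O)CN=[N+]=[N-]
A11 | alternative 3 | ethyl 4,7-dibromo-1H-indole-2-carboxylate | CCOC(=O)c1cc2c(Br)ccc(Br)c2[nH]1
A12 | alternative 3 | 4,7-dibromo-1H-indole | Brc1ccc(Br)c2[nH]ccc12
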